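## Retrosynthetic overview

1. The target is reached by removing three MOM ethers; the C7 oxygen of ring A is put in just before that by a sterically controlled C–H borylation/oxidation of the finished flavanone core.
2. Ring C comes from a one-carbon radical ring expansion (stepwise 1,2-acyl shift) of a 2-aryl-2-(iodomethyl)benzofuran-3-one; the ring-expanded C2 radical is quenched by an enantioselective hydrogen-atom transfer that sets (2S).
3. The quaternary benzofuranone comes from a one-pot Pd2(dba)3/XPhos enolate arylation of a ring A benzofuran-3-one with the ring B aryl iodide, followed by C-alkylation with CH2I2.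
4. The ring A benzofuranone is built from resorcinol (MOM ethers, ortho-lithiation, chloroacetyl Weinreb amide, ring closure). The ring B iodide is built from catechol (MOM ethers, ortho-lithiation/prenylation, C–H borylation/iodination).
5. Ring order: both benzene rings are bought; the five-membered furanone ring is closed on ring A first and is then expanded to the six-membered ring C.

Assumption: the sense of induction of the new peptide thiol cannot be predicted, so the hand that gives (2S) is used (screening settles the choice).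

## Route

Step 1
Reactants: 1 resorcinol
Product: 2 1,3-bis(methoxymethoxy)benzene
Conditions: NaH (2.4 equiv), MOMCl (2.4 equiv), DMF, 0 → 25 °C
Reagents that add atoms: chloromethyl methyl ether (MOMCl), COCCl
Why: Williamson-type O-alkylation of the bis-phenoxide gives two MOM acetal ethers that direct the next lithiation and are removed together at the end.

Step 2
Reactants: 2 1,3-bis(methoxymethoxy)benzene; 3 2-chloro-N-methoxy-N-methylacetamide
Product: 6 2-chloro-1-[2,6-bis(methoxymethoxy)phenyl]ethan-1-one, via aryllithium 4 (not isolated), via Weinreb tetrahedral adduct 5 (not isolated)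
Conditions: n-BuLi (1.1 equiv), THF, 0 → 25 °C; then 3 (1.2 equiv), –78 °C; AcOH quench
Reagents that add atoms: n-butyllithium, [Li]CCCC (its lithium stays in 4 and 5 only)
Why: Directed ortho-metalation at C2, flanked by both OMOM groups, is followed by a Weinreb ketone synthesis in which the chelated adduct prevents over-addition.

Step 3
Reactants: 6 2-chloro-1-[2,6-bis(methoxymethoxy)phenyl]ethan-1-one
Product: 8 4-(methoxymethoxy)-1-benzofuran-3(2H)-one, via monophenol 7 (not isolated)
Conditions: TsOH·H2O (10 mol%), MeOH, 25 °C (stopped at mono-cleavage); then NaOAc (3 equiv), 60 °C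
Reagents that add atoms: none
Why: Carbonyl-assisted acetal methanolysis removes one ortho MOM group (the second is slowed by the new O–H···O=C hydrogen bond), and the phenol then closes the furanone ring by intramolecular Williamson etherification (5-exo-tet).

Step 4
Reactants: 9 catechol
Product: 10 1,2-bis(methoxymethoxy)benzene
Conditions: NaH (2.4 equiv), MOMCl (2.4 equiv), DMF, 0 → 25 °C
Reagents that add atoms: chloromethyl methyl ether (MOMCl), COCCl
Why: Williamson-type O-alkylation protects both phenols as MOM ethers, which also direct the lithiation of step 5.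

Step 5
Reactants: 10 1,2-bis(methoxymethoxy)benzene; 11 prenyl bromide (1-bromo-3-methylbut-2-ene)
Product: 13 1,2-bis(methoxymethoxy)-3-(3-methylbut-2-en-1-yl)benzene, via aryllithium 12 (not isolated)
Conditions: n-BuLi (1.1 equiv), THF, 0 → 25 °C; then CuI (10 mol%), 11 (1.2 equiv), –78 → 25 °C
Reagents that add atoms: n-butyllithium, [Li]CCCC (its lithium stays in 12 only)
Why: Directed ortho-metalation next to OMOM is followed by copper-catalysed allylic substitution at the primary carbon (SN2), which keeps the linear prenyl group.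

Step 6
Reactants: 13 1,2-bis(methoxymethoxy)-3-(3-methylbut-2-en-1-yl)benzene
Product: 15 5-iodo-1,2-bis(methoxymethoxy)-3-(3-methylbut-2-en-1-yl)benzene, via aryl pinacol boronate 14 (not isolated)
Conditions: [Ir(OMe)(cod)]2 (1.5 mol%), 4,4'-di-tert-butyl-2,2'-bipyridine (3 mol%), B2pin2 (0.55 equiv), THF, 80 °C; then CuI (10 mol%), 1,10-phenanthroline (20 mol%), KI (1.5 equiv), MeOH/H2O, air, 80 °C
Reagents that add atoms: bis(pinacolato)diboron, CC1(C)OB(OC1(C)C)B1OC(C)(C)C(C)(C)O1 (its boron stays in 14 only); potassium iodide, [K+].[I-]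
Why: Sterically controlled iridium-catalysed C–H borylation hits C5, the only C–H with two unsubstituted neighbours, and copper-catalysed aerobic iododeboronation then gives the iodide without any electrophilic halogen that would attack the prenyl alkene.

Step 7
Reactants: 8 4-(methoxymethoxy)-1-benzofuran-3(2H)-one; 15 5-iodo-1,2-bis(methoxymethoxy)-3-(3-methylbut-2-en-1-yl)benzene; 16 diiodomethane
Product: 18 racemic 2-[3,4-bis(methoxymethoxy)-5-(3-methylbut-2-en-1-yl)phenyl]-2-(iodomethyl)-4-(methoxymethoxy)-1-benzofuran-3(2H)-one, via sodium enolate 17 (not isolated)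
Conditions: Pd2(dba)3 (2.5 mol%), XPhos (6 mol%), NaOt-Bu (2.3 equiv), THF, 65 °C; then CH2I2 (5 equiv), 50 °C
Reagents that add atoms: sodium tert-butoxide, CC(C)(C)[O-].[Na+] (its sodium stays in 17 only)
Why: Buchwald–Hartwig-type α-arylation of the ketone enolate leaves the more acidic 2-aryl ketone as its enolate, which is C-alkylated in the same flask by excess CH2I2 to give the quaternary iodomethyl ketone (racemic; this centre is erased in step 8).

Step 8
Reactants: 18 racemic 2-[3,4-bis(methoxymethoxy)-5-(3-methylbut-2-en-1-yl)phenyl]-2-(iodomethyl)-4-(methoxymethoxy)-1-benzofuran-3(2H)-one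
Product: 19 (2S)-2-[3,4-bis(methoxymethoxy)-5-(3-methylbut-2-en-1-yl)phenyl]-5-(methoxymethoxy)-2,3-dihydro-4H-chromen-4-one
Conditions: 4CzIPN (2 mol%), peptide thiol Boc-Cys-Pro-Aib-Phe-NMe2 (5 mol%; Pro of the opposite series to Cys and Phe; peptide enantiomer chosen for the (2S) product), HCO2Na (1.5 equiv), DMSO (0.02 M), 450 nm LEDs, 15 °C
Reagents that add atoms: none
Why: Proposed new method: the CO2 radical anion (made from formate by the thiyl radical) removes iodine from 18 to give a primary radical that adds 3-exo to the C3 ketone, and β-scission of the old C2–C3 bond of the cyclopropyloxy radical (net 1,2-acyl shift, one-carbon ring expansion) gives the tertiary benzylic α-aryloxy C2 radical of the chroman-4-one, which takes hydrogen on one face from the cysteine S–H of the β-turn peptide (held to the C4 carbonyl and O1 by its N–H bonds) to set (2S), the thiyl radical then restarting the chain with formate; the closest known reaction types are the racemic Dowd–Beckwith ring expansion of α-halomethyl cyclic ketones, formate/thiol chain dehalogenation, and peptide-thiol enantioselective hydrogen-atom transfer to prochiral radicals.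

Step 9
Reactants: 19 (2S)-2-[3,4-bis(methoxymethoxy)-5-(3-methylbut-2-en-1-yl)phenyl]-5-(methoxymethoxy)-2,3-dihydro-4H-chromen-4-one
Product: 21 (2S)-2-[3,4-bis(methoxymethoxy)-5-(3-methylbut-2-en-1-yl)phenyl]-7-hydroxy-5-(methoxymethoxy)-2,3-dihydro-4H-chromen-4-one, via C7 pinacol boronate 20 (not isolated)
Conditions: [Ir(OMe)(cod)]2 (3 mol%), 4,4'-di-tert-butyl-2,2'-bipyridine (6 mol%), B2pin2 (0.6 equiv), THF, 60 °C; then 30% aq. H2O2, pH 7 phosphate buffer, THF, 0 → 25 °C
Reagents that add atoms: bis(pinacolato)diboron, CC1(C)OB(OC1(C)C)B1OC(C)(C)C(C)(C)O1 (its boron stays in 20 only); hydrogen peroxide, OO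
Why: Sterically controlled iridium-catalysed C–H borylation selects C7 (the only C–H with two unsubstituted neighbours; both ring B C–H bonds are flanked), and buffered peroxide oxidation of the C–B bond gives the phenol under neutral conditions that leave C2 untouched.

Step 10
Reactants: 21 (2S)-2-[3,4-bis(methoxymethoxy)-5-(3-methylbut-2-en-1-yl)phenyl]-7-hydroxy-5-(methoxymethoxy)-2,3-dihydro-4H-chromen-4-one
Product: 22 sigmoidin B
Conditions: 3 M aq. HCl/MeOH (1:4), 45 °C
Reagents that add atoms: none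
Why: Acid-catalysed acetal methanolysis removes all three MOM ethers; the flavanone C2 centre is stable to acid (ring opening to the chalcone needs base) and the prenyl group tolerates this mild acid.

## Compound list

1 | resorcinol (benzene-1,3-diol) | Oc1cccc(O)c1 | starting material
2 | 1,3-bis(methoxymethoxy)benzene | COCOc1cccc(OCOC)c1 | intermediate
3 | 2-chloro-N-methoxy-N-methylacetamide | CON(C)C(=O)CCl | starting material
4 | [2,6-bis(methoxymethoxy)phenyl]lithium | [Li]c1c(OCOC)cccc1OCOC | intermediate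
5 | lithium 2-chloro-1-[2,6-bis(methoxymethoxy)phenyl]-1-[methoxy(methyl)amino]ethan-1-olate | [Li+].[O-]C(CCl)(N(C)OC)c1c(OCOC)cccc1OCOC | intermediate
6 | 2-chloro-1-[2,6-bis(methoxymethoxy)phenyl]ethan-1-one | COCOc1cccc(OCOC)c1C(=O)CCl | intermediate
7 | 2-chloro-1-[2-hydroxy-6-(methoxymethoxy)phenyl]ethan-1-one | COCOc1cccc(O)c1C(=O)CCl | intermediate
8 | 4-(methoxymethoxy)-1-benzofuran-3(2H)-one | COCOc1cccc2OCC(=O)c12 | intermediate
9 | catechol (benzene-1,2-diol) | Oc1ccccc1O | starting material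
10 | 1,2-bis(methoxymethoxy)benzene | COCOc1ccccc1OCOC | intermediate
11 | prenyl bromide (1-bromo-3-methylbut-2-ene) | CC(C)=CCBr | starting material
12 | [2,3-bis(methoxymethoxy)phenyl]lithium | [Li]c1cccc(OCOC)c1OCOC | intermediate
13 | 1,2-bis(methoxymethoxy)-3-(3-methylbut-2-en-1-yl)benzene | CC(C)=CCc1cccc(OCOC)c1OCOC | intermediate
14 | 2-[3,4-bis(methoxymethoxy)-5-(3-methylbut-2-en-1-yl)phenyl]-4,4,5,5-tetramethyl-1,3,2-dioxaborolane | CC(C)=CCc1cc(B2OC(C)(C)C(C)(C)O2)cc(OCOC)c1OCOC | intermediate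
15 | 5-iodo-1,2-bis(methoxymethoxy)-3-(3-methylbut-2-en-1-yl)benzene | CC(C)=CCc1cc(I)cc(OCOC)c1OCOC | intermediate
16 | diiodomethane | ICI | starting material
17 | sodium 2-[3,4-bis(methoxymethoxy)-5-(3-methylbut-2-en-1-yl)phenyl]-4-(methoxymethoxy)-1-benzofuran-3-olate | [Na+].[O-]c1c(-c2cc(CC=C(C)C)c(OCOC)c(OCOC)c2)oc2cccc(OCOC)c12 | intermediate
18 | racemic 2-[3,4-bis(methoxymethoxy)-5-(3-methylbut-2-en-1-yl)phenyl]-2-(iodomethyl)-4-(methoxymethoxy)-1-benzofuran-3(2H)-one | CC(C)=CCc1cc(C2(CI)Oc3cccc(OCOC)c3C2=O)cc(OCOC)c1OCOC | intermediate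
19 | (2S)-2-[3,4-bis(methoxymethoxy)-5-(3-methylbut-2-en-1-yl)phenyl]-5-(methoxymethoxy)-2,3-dihydro-4H-chromen-4-one | CC(C)=CCc1cc([C@@H]2CC(=O)c3c(OCOC)cccc3O2)cc(OCOC)c1OCOC | intermediate
20 | (2S)-2-[3,4-bis(methoxymethoxy)-5-(3-methylbut-2-en-1-yl)phenyl]-5-(methoxymethoxy)-7-(4,4,5,5-tetramethyl-1,3,2-dioxaborolan-2-yl)-2,3-dihydro-4H-chromen-4-one | CC(C)=CCc1cc([C@@H]2CC(=O)c3c(OCOC)cc(B4OC(C)(C)C(C)(C)O4)cc3O2)cc(OCOC)c1OCOC | intermediate
21 | (2S)-2-[3,4-bis(methoxymethoxy)-5-(3-methylbut-2-en-1-yl)phenyl]-7-hydroxy-5-(methoxymethoxy)-2,3-dihydro-4H-chromen-4-one | CC(C)=CCc1cc([C@@H]2CC(=O)c3c(OCOC)cc(O)cc3O2)cc(OCOC)c1OCOC | intermediate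
22 | sigmoidin B, (2S)-2-[3,4-dihydroxy-5-(3-methylbut-2-en-1-yl)phenyl]-5,7-dihydroxy-2,3-dihydro-4H-chromen-4-one | CC(C)=CCc1cc([C@@H]2CC(=O)c3c(O)cc(O)cc3O2)cc(O)c1O | target

## Step count and risks

Total steps: 10. Longest linear sequence: 7 (steps 1, 2, 3, 7, 8, 9, 10 from resorcinol; equally 4, 5, 6, 7, 8, 9, 10 from catechol).

**Step 8 (the proposed new step) is the most likely to fail.** The primary radical may be reduced before it rearranges, the ring B aryl group may shift instead (neophyl-type 1,2-aryl shift), the thiyl radical may add to the prenyl alkene, and the enantioselectivity may be moderate. The fallback uses known chemistry and sets out from 18. A classical tin-mediated Dowd–Beckwith ring expansion (Bu3SnH added slowly, AIBN, benzene, 80 °C) gives racemic 2-[3,4-bis(methoxymethoxy)-5-(3-methylbut-2-en-1-yl)phenyl]-5-(methoxymethoxy)-2,3-dihydro-4H-chromen-4-one F4. Preparative HPLC on a chiral stationary phase (amylose tris(3,5-dimethylphenylcarbamate)) separates it into 19 and the unwanted (2R)-2-[3,4-bis(methoxymethoxy)-5-(3-methylbut-2-en-1-yl)phenyl]-5-(methoxymethoxy)-2,3-dihydro-4H-chromen-4-one F5. The fallback comes back to the route at 19.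

**Step 7 is the second risk.** Ketone 8 can self-condense under base, the aryl iodide may slow the palladium cycle, and the enolate may alkylate on oxygen. The fallback reverses the polarity of the C2–aryl bond formation and sets out from 8 and 15. Ketone 8 is brominated at C2 (CuBr2, EtOAc, 60 °C) to 2-bromo-4-(methoxymethoxy)-1-benzofuran-3(2H)-one F1. Iodide 15 is turned by zinc insertion (Zn dust, LiCl, THF, 50 °C) into [3,4-bis(methoxymethoxy)-5-(3-methylbut-2-en-1-yl)phenyl]zinc iodide F2. A nickel-catalysed Negishi arylation of the α-bromo ketone (NiCl2(dme), pybox ligand, THF/glyme, –30 °C) joins F1 and F2 to racemic 2-[3,4-bis(methoxymethoxy)-5-(3-methylbut-2-en-1-yl)phenyl]-4-(methoxymethoxy)-1-benzofuran-3(2H)-one F3, kept under argon. Alkylation of F3 with CH2I2 (K2CO3, DMF, 40 °C) gives 18, where the fallback comes back to the route.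

**Step 9 is the third risk.** The iridium catalyst may touch the prenyl alkene or C8, or HBpin may reduce the ketone on this late intermediate. The fallback brings the third ring A oxygen in at the start, on a simple arene, at the cost of two more steps; it sets out from 2.
- The borylation/oxidation conditions of step 9 applied to 2 give, via 2-[3,5-bis(methoxymethoxy)phenyl]-4,4,5,5-tetramethyl-1,3,2-dioxaborolane F6, 3,5-bis(methoxymethoxy)phenol F7.
- NaH/MOMCl turns F7 into 1,3,5-tris(methoxymethoxy)benzene F8.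
- n-BuLi gives [2,4,6-tris(methoxymethoxy)phenyl]lithium F9, which adds to 3 to give the adduct lithium 2-chloro-1-[methoxy(methyl)amino]-1-[2,4,6-tris(methoxymethoxy)phenyl]ethan-1-olate F10 and, after quench, 2-chloro-1-[2,4,6-tris(methoxymethoxy)phenyl]ethan-1-one F11.
- The conditions of step 3 give, via 2-chloro-1-[2-hydroxy-4,6-bis(methoxymethoxy)phenyl]ethan-1-one F12, 4,6-bis(methoxymethoxy)-1-benzofuran-3(2H)-one F13.
- The conditions of step 7 with 15 and 16 give, via sodium 2-[3,4-bis(methoxymethoxy)-5-(3-methylbut-2-en-1-yl)phenyl]-4,6-bis(methoxymethoxy)-1-benzofuran-3-olate F14, racemic 2-[3,4-bis(methoxymethoxy)-5-(3-methylbut-2-en-1-yl)phenyl]-2-(iodomethyl)-4,6-bis(methoxymethoxy)-1-benzofuran-3(2H)-one F15.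
- The conditions of step 8 give (2S)-2-[3,4-bis(methoxymethoxy)-5-(3-methylbut-2-en-1-yl)phenyl]-5,7-bis(methoxymethoxy)-2,3-dihydro-4H-chromen-4-one F16.
- The conditions of step 10 convert F16 directly into 22, where the fallback comes back to the route.

## Further compounds

F1 | step 7 | 2-bromo-4-(methoxymethoxy)-1-benzofuran-3(2H)-one | COCOc1cccc2OC(Br)C(=O)c12
F2 | step 7 | [3,4-bis(methoxymethoxy)-5-(3-methylbut-2-en-1-yl)phenyl]zinc iodide | CC(C)=CCc1cc([Zn]I)cc(OCOC)c1OCOC
F3 | step 7 | racemic 2-[3,4-bis(methoxymethoxy)-5-(3-methylbut-2-en-1-yl)phenyl]-4-(methoxymethoxy)-1-benzofuran-3(2H)-one | CC(C)=CCc1cc(C2Oc3cccc(OCOC)c3C2=O)cc(OCOC)c1OCOC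
F4 | step 8 | racemic 2-[3,4-bis(methoxymethoxy)-5-(3-methylbut-2-en-1-yl)phenyl]-5-(methoxymethoxy)-2,3-dihydro-4H-chromen-4-one | CC(C)=CCc1cc(C2CC(=O)c3c(OCOC)cccc3O2)cc(OCOC)c1OCOC
F5 | step 8 | (2R)-2-[3,4-bis(methoxymethoxy)-5-(3-methylbut-2-en-1-yl)phenyl]-5-(methoxymethoxy)-2,3-dihydro-4H-chromen-4-one | CC(C)=CCc1cc([C@H]2CC(=O)c3c(OCOC)cccc3O2)cc(OCOC)c1OCOC
F6 | step 9 | 2-[3,5-bis(methoxymethoxy)phenyl]-4,4,5,5-tetramethyl-1,3,2-dioxaborolane | COCOc1cc(B2OC(C)(C)C(C)(C)O2)cc(OCOC)c1
F7 | step 9 | 3,5-bis(methoxymethoxy)phenol | COCOc1cc(O)cc(OCOC)c1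
F8 | step 9 | 1,3,5-tris(methoxymethoxy)benzene | COCOc1cc(OCOC)cc(OCOC)c1
F9 | step 9 | [2,4,6-tris(methoxymethoxy)phenyl]lithium | [Li]c1c(OCOC)cc(OCOC)cc1OCOC
F10 | step 9 | lithium 2-chloro-1-[methoxy(methyl)amino]-1-[2,4,6-tris(methoxymethoxy)phenyl]ethan-1-olate | [Li+].[O-]C(CCl)(N(C)OC)c1c(OCOC)cc(OCOC)cc1OCOC
F11 | step 9 | 2-chloro-1-[2,4,6-tris(methoxymethoxy)phenyl]ethan-1-one | COCOc1cc(OCOC)c(C(=O)CCl)c(OCOC)c1
F12 | step 9 | 2-chloro-1-[2-hydroxy-4,6-bis(methoxymethoxy)phenyl]ethan-1-one | COCOc1cc(O)c(C(=O)CCl)c(OCOC)c1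
F13 | step 9 | 4,6-bis(methoxymethoxy)-1-benzofuran-3(2H)-one | COCOc1cc(OCOC)c2C(=O)COc2c1
F14 | step 9 | sodium 2-[3,4-bis(methoxymethoxy)-5-(3-methylbut-2-en-1-yl)phenyl]-4,6-bis(methoxymethoxy)-1-benzofuran-3-olate | [Na+].[O-]c1c(-c2cc(CC=C(C)C)c(OCOC)c(OCOC)c2)oc2cc(OCOC)cc(OCOC)c12
F15 | step 9 | racemic 2-[3,4-bis(methoxymethoxy)-5-(3-methylbut-2-en-1-yl)phenyl]-2-(iodomethyl)-4,6-bis(methoxymethoxy)-1-benzofuran-3(2H)-one | CC(C)=CCc1cc(C2(CI)Oc3cc(OCOC)cc(OCOC)c3C2=O)cc(OCOC)c1OCOC
F16 | step 9 | (2S)-2-[3,4-bis(methoxymethoxy)-5-(3-methylbut-2-en-1-yl)phenyl]-5,7-bis(methoxymethoxy)-2,3-dihydro-4H-chromen-4-one | CC(C)=CCc1cc([C@@H]2CC(=O)c3c(OCOC)cc(OCOC)cc3O2)cc(OCOC)c1OCOC
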